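**Plan**

Numbering: the core is 2-oxabicyclo[4.2.0]oct-4-en-3-one (ring A = O2–C3(=O)–C4=C5(OMe)–C6–C1; cyclobutane = C1, C6, C7, C8); ring B is the aromatic pyranone on C8.
Retrosynthetic cuts, in order: (a) the C1–CH= bond of the styryl group; (b) ring B, back to a lactone carbonyl on C8 plus an acetoacetate unit; (c) the cyclobutane bonds C1–C8 and C6–C7; (d) an ester tether between a pyranone carbinol and a cinnamic acid.
Forward: a 6-(1-hydroxyethyl)-4-methoxy-2-pyranone is esterified with silyl-protected p-coumaric acid; a sensitised intramolecular [2+2] dearomatises the pyranone, so ring A and the cyclobutane arise together, with a γ-lactone as temporary ring; that lactone is opened and grown into ring B; the styryl unit is joined last.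
Enabling feature: C1 is the ring-fusion carbon shared by the cyclobutane and ring A and carries the lactone oxygen O2. A radical there is oxygen-stabilised and can bond only on the convex face (a trans-fused four/six system is out of reach), so the exocyclic carbinol carbon on C1 (tether anchor and stereocontrol element) can be expelled as acetaldehyde and replaced by the E-styryl group of a vinyl sulfone.
Stereochemistry: one carbinol stereocentre from a catalytic asymmetric methyl addition directs the [2+2] (allylic 1,3-strain), which fixes C6, C7 and C8; C1 is re-formed in the key step under control of the ring fusion; the E-alkene comes from the E-sulfone.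

Key step: step 9

Remark: (+)-DAIB is assumed to deliver methyl to the aldehyde face that gives the R carbinol, the mirror image of the S-selective (−)-DAIB/aryl aldehyde case; if the ring oxygen reverses the sense, the antipodal ligand is used.

Step 1
Reactants: 1 4-methoxy-6-methyl-2H-pyran-2-one
Product: 2 4-methoxy-2-oxo-2H-pyran-6-carbaldehyde
Conditions: SeO2 (2 equiv), 1,4-dioxane, 150 °C (sealed tube)
Reagents that add atoms: selenium dioxide, O=[Se]=O
Why: Riley oxidation; SeO2 should oxidise the activated (allylic, vinylogous) C6 methyl group of the pyranone to the aldehyde by ene reaction and [2,3]-sigmatropic shift.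

Step 2
Reactants: 2 4-methoxy-2-oxo-2H-pyran-6-carbaldehyde
Product: 3 6-[(1R)-1-hydroxyethyl]-4-methoxy-2H-pyran-2-one
Conditions: Me2Zn (2.5 equiv), (2R)-(+)-3-exo-(dimethylamino)isoborneol [(+)-DAIB] (10 mol %), toluene, 0 °C; then 1 M HCl
Reagents that add atoms: dimethylzinc, C[Zn]C
Why: Amino-alcohol-catalysed enantioselective addition of a dialkylzinc to an aldehyde; the chiral zinc aminoalkoxide should deliver methyl to one aldehyde face and so set the R carbinol centre, the only stereocentre brought in from outside.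

Step 3
Reactants: 4 (E)-4-hydroxycinnamic acid
Product: 6 (E)-4-(triisopropylsilyloxy)cinnamic acid, via bis-silyl ester 5 (not isolated)
Conditions: TIPSCl (2.2 equiv), imidazole (4.4 equiv), DMF, 25 °C; then AcOH, THF/H2O, 25 °C
Reagents that add atoms: chlorotriisopropylsilane, CC(C)[Si](Cl)(C(C)C)C(C)C
Why: Silylation of phenol and carboxyl followed by selective hydrolysis of the labile silyl ester should leave the robust aryl silyl ether (silyl protection).

Step 4
Reactants: 3 6-[(1R)-1-hydroxyethyl]-4-methoxy-2H-pyran-2-one; 6 (E)-4-(triisopropylsilyloxy)cinnamic acid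
Product: 7 (1R)-1-(4-methoxy-2-oxo-2H-pyran-6-yl)ethyl (2E)-3-[4-(triisopropylsilyloxy)phenyl]prop-2-enoate
Conditions: EDC·HCl (1.3 equiv), DMAP (0.2 equiv), CH2Cl2, 0 → 25 °C
Reagents that add atoms: none
Why: Steglich esterification acylates the carbinol oxygen without touching the C–O stereocentre, which is retained.

Step 5
Reactants: 7 (1R)-1-(4-methoxy-2-oxo-2H-pyran-6-yl)ethyl (2E)-3-[4-(triisopropylsilyloxy)phenyl]prop-2-enoate
Product: 9 tricyclic bis-lactone (cyclobutane fused to ring A across C1–C6 and to a γ-butyrolactone C1–CH(CH3)–O–C(=O)–C8 across C1–C8; aryl on C7 trans to the lactone carbonyl; lactone methyl cis to O2), via triplet 1,4-biradical 8 (not isolated)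
Conditions: Ir[dF(CF3)ppy]2(dtbbpy)PF6 (1 mol %), degassed MeCN (2 mM), 450 nm LEDs, 40 °C
Reagents that add atoms: none
Why: Intramolecular [2+2] photocycloaddition by triplet energy transfer to the cinnamate; the cinnamate α-carbon should bond first to C6 of the pyranone (five-membered ring, rule of five) and the benzylic carbon then to C5, both ring fusions being necessarily cis, the carbinol methyl avoiding allylic 1,3-strain with H5 so that one pyranone face is attacked, and the aryl group settling trans to the lactone carbonyl.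

Step 6
Reactants: 9 tricyclic bis-lactone
Product: 11 (1R,6S,7S,8S)-8-(4-hydroxy-2-oxo-2H-pyran-6-yl)-1-[(1R)-1-hydroxyethyl]-5-methoxy-7-[4-(triisopropylsilyloxy)phenyl]-2-oxabicyclo[4.2.0]oct-4-en-3-one, via hydroxy triketo ester 10 (not isolated)
Conditions: methyl acetoacetate (3 equiv), NaH (3 equiv), nBuLi (3 equiv), THF, 0 °C; add 9, −78 → −40 °C; AcOH, −78 °C, aqueous work-up; then DBU (1.2 equiv), PhMe, 25 → 50 °C; 1 M HCl
Reagents that add atoms: methyl acetoacetate, COC(=O)CC(C)=O
Why: Claisen-type γ-acylation of the acetoacetate dianion by the strained γ-lactone (more electrophilic than the vinylogous carbonate carbonyl of ring A) should open the tether, and DBU should then close the 3,5-dioxo ester to the 4-hydroxy-2-pyranone by enol lactonisation; no stereocentre is formed or touched.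

Step 7
Reactants: 11 (1R,6S,7S,8S)-8-(4-hydroxy-2-oxo-2H-pyran-6-yl)-1-[(1R)-1-hydroxyethyl]-5-methoxy-7-[4-(triisopropylsilyloxy)phenyl]-2-oxabicyclo[4.2.0]oct-4-en-3-one
Product: 12 (1R,6S,7S,8S)-1-[(1R)-1-hydroxyethyl]-5-methoxy-8-(4-methoxy-2-oxo-2H-pyran-6-yl)-7-[4-(triisopropylsilyloxy)phenyl]-2-oxabicyclo[4.2.0]oct-4-en-3-one
Conditions: Me2SO4 (1.3 equiv), K2CO3 (2 equiv), acetone, 45 °C
Reagents that add atoms: dimethyl sulfate, COS(=O)(=O)OC
Why: O-methylation of the acidic 4-hydroxy-2-pyranone (a vinylogous acid) with dimethyl sulfate and carbonate, the standard entry to 4-methoxy-2-pyranones; K2CO3 does not deprotonate the secondary alcohol, which should stay free.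

Step 8
Reactants: 6 (E)-4-(triisopropylsilyloxy)cinnamic acid
Product: 13 (E)-2-[4-(triisopropylsilyloxy)phenyl]ethenyl phenyl sulfone
Conditions: PhSO2Na (2 equiv), CuO (20 mol %), KI (1.5 equiv), DMSO, air, 100 °C
Reagents that add atoms: sodium benzenesulfinate, [Na+].[O-]S(=O)c1ccccc1
Why: Copper-catalysed aerobic decarboxylative sulfonylation of a cinnamic acid; the sulfonyl radical should add at the α-carbon and oxidative decarboxylation of the benzylic adduct should give the E-vinyl sulfone.

Step 9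
Reactants: 12 (1R,6S,7S,8S)-1-[(1R)-1-hydroxyethyl]-5-methoxy-8-(4-methoxy-2-oxo-2H-pyran-6-yl)-7-[4-(triisopropylsilyloxy)phenyl]-2-oxabicyclo[4.2.0]oct-4-en-3-one; 13 (E)-2-[4-(triisopropylsilyloxy)phenyl]ethenyl phenyl sulfone
Product: 16 (1R,6S,7S,8S)-5-methoxy-8-(4-methoxy-2-oxo-2H-pyran-6-yl)-7-[4-(triisopropylsilyloxy)phenyl]-1-{(E)-2-[4-(triisopropylsilyloxy)phenyl]ethenyl}-2-oxabicyclo[4.2.0]oct-4-en-3-one, via alkoxy radical 14 (not isolated), via ring-fusion radical 15 (not isolated)
Conditions: 13 (3 equiv), CeCl3 (10 mol %), nBu4NCl (30 mol %), MeCN (0.3 M), 400 nm LEDs, argon, 25 °C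
Reagents that add atoms: none
Why: Proposed new method: the carbinol of 12 binds tetravalent cerium and 400 nm ligand-to-metal charge transfer homolyses the Ce–O bond to alkoxy radical 14, whose β-scission expels acetaldehyde and leaves the tertiary, O2-stabilised radical 15 at C1; 15 adds to the sulfonyl-bearing carbon of 13 and the benzylic adduct radical loses PhSO2•, which reoxidises trivalent cerium and ends as sulfinate, so the cycle is redox-neutral. The closest known reaction types are the cerium-photocatalysed dehydroxymethylation and ring opening of alcohols through alkoxy radicals with Giese trapping, and the addition–fragmentation vinylation of alkyl radicals by vinyl sulfones. No ring is closed. The only new stereocentre, C1, is fixed by the substrate: a trans-fused cyclobutane/δ-lactone containing the planar O2–C3(=O)–C4=C5 unit is out of reach, so the C–C bond can form only on the convex face, cis to H6, whatever the configuration of the lost carbinol carbon, and the E-alkene follows from the E-sulfone and the preferred geometry of the β-sulfonyl radical elimination. The step needs β-scission toward C1 and not loss of methyl or 1,5-hydrogen transfer from the benzylic C7–H, which the oxygen substituent and the congestion at C1 should secure, and capture of 15 faster than opening of its cyclobutane, which an excess of the electron-poor sulfone at high concentration should serve.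

Step 10
Reactants: 16 (1R,6S,7S,8S)-5-methoxy-8-(4-methoxy-2-oxo-2H-pyran-6-yl)-7-[4-(triisopropylsilyloxy)phenyl]-1-{(E)-2-[4-(triisopropylsilyloxy)phenyl]ethenyl}-2-oxabicyclo[4.2.0]oct-4-en-3-one
Product: 17 (1R,6S,7S,8S)-7-(4-hydroxyphenyl)-1-[(E)-2-(4-hydroxyphenyl)ethenyl]-5-methoxy-8-(4-methoxy-2-oxo-2H-pyran-6-yl)-2-oxabicyclo[4.2.0]oct-4-en-3-one
Conditions: TBAF (2.4 equiv), AcOH (2.4 equiv), THF, 0 °C
Reagents that add atoms: none
Why: Fluoride-induced cleavage of both aryl silyl ethers (desilylation), buffered with acetic acid so that the lactones and the tertiary allylic C1–O2 bond are not exposed to base; no stereocentre is affected.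

**Compound list**

1 | 4-methoxy-6-methyl-2H-pyran-2-one | COc1cc(C)oc(=O)c1 | starting material
2 | 4-methoxy-2-oxo-2H-pyran-6-carbaldehyde | COc1cc(C=O)oc(=O)c1 | intermediate
3 | 6-[(1R)-1-hydroxyethyl]-4-methoxy-2H-pyran-2-one | C[C@@H](O)c1cc(OC)cc(=O)o1 | intermediate
4 | (E)-4-hydroxycinnamic acid (p-coumaric acid) | OC(=O)/C=C/c1ccc(O)cc1 | starting material
5 | triisopropylsilyl (E)-4-(triisopropylsilyloxy)cinnamate | CC(C)[Si](OC(=O)/C=C/c1ccc(O[Si](C(C)C)(C(C)C)C(C)C)cc1)(C(C)C)C(C)C | intermediate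
6 | (E)-4-(triisopropylsilyloxy)cinnamic acid | OC(=O)/C=C/c1ccc(O[Si](C(C)C)(C(C)C)C(C)C)cc1 | intermediate
7 | (1R)-1-(4-methoxy-2-oxo-2H-pyran-6-yl)ethyl (2E)-3-[4-(triisopropylsilyloxy)phenyl]prop-2-enoate | C[C@@H](OC(=O)/C=C/c1ccc(O[Si](C(C)C)(C(C)C)C(C)C)cc1)c1cc(OC)cc(=O)o1 | intermediate
8 | triplet 1,4-biradical (γ-lactone closed by the Cα–C6 bond; radical centres at C5 of ring A and at the benzylic carbon) | COC1=CC(=O)O[C@@]2([CH]1)[C@@H](C)OC(=O)[C@@H]2[CH]c1ccc(O[Si](C(C)C)(C(C)C)C(C)C)cc1 | intermediate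
9 | tricyclic bis-lactone: cyclobutane fused to ring A across C1–C6 and to a γ-butyrolactone [C1–CH(CH3)–O–C(=O)–C8] across C1–C8; 4-(triisopropylsilyloxy)phenyl on C7 trans to the lactone carbonyl and cis to C5; lactone methyl cis to O2 | COC1=CC(=O)O[C@]2([C@@H](C)OC3=O)[C@H]1[C@H](c1ccc(O[Si](C(C)C)(C(C)C)C(C)C)cc1)[C@H]23 | intermediate
10 | ring-opened hydroxy triketo ester: C8 carries C(=O)CH2C(=O)CH2CO2Me, C1 carries (R)-CH(OH)CH3, ring configuration as in 9 | COC1=CC(=O)O[C@]2([C@@H](C)O)[C@H]1[C@H](c1ccc(O[Si](C(C)C)(C(C)C)C(C)C)cc1)[C@H]2C(=O)CC(=O)CC(=O)OC | intermediate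
11 | (1R,6S,7S,8S)-8-(4-hydroxy-2-oxo-2H-pyran-6-yl)-1-[(1R)-1-hydroxyethyl]-5-methoxy-7-[4-(triisopropylsilyloxy)phenyl]-2-oxabicyclo[4.2.0]oct-4-en-3-one | COC1=CC(=O)O[C@]2([C@@H](C)O)[C@H]1[C@H](c1ccc(O[Si](C(C)C)(C(C)C)C(C)C)cc1)[C@H]2c1cc(O)cc(=O)o1 | intermediate
12 | (1R,6S,7S,8S)-1-[(1R)-1-hydroxyethyl]-5-methoxy-8-(4-methoxy-2-oxo-2H-pyran-6-yl)-7-[4-(triisopropylsilyloxy)phenyl]-2-oxabicyclo[4.2.0]oct-4-en-3-one | COC1=CC(=O)O[C@]2([C@@H](C)O)[C@H]1[C@H](c1ccc(O[Si](C(C)C)(C(C)C)C(C)C)cc1)[C@H]2c1cc(OC)cc(=O)o1 | intermediate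
13 | (E)-2-[4-(triisopropylsilyloxy)phenyl]ethenyl phenyl sulfone | O=S(=O)(/C=C/c1ccc(O[Si](C(C)C)(C(C)C)C(C)C)cc1)c1ccccc1 | intermediate
14 | alkoxy radical of 12 (oxygen-centred radical on the carbinol) | COC1=CC(=O)O[C@]2([C@@H](C)[O])[C@H]1[C@H](c1ccc(O[Si](C(C)C)(C(C)C)C(C)C)cc1)[C@H]2c1cc(OC)cc(=O)o1 | intermediate
15 | ring-fusion radical (carbon-centred radical at C1, C6/C7/C8 as in 12) | COC1=CC(=O)O[C]2[C@H]1[C@H](c1ccc(O[Si](C(C)C)(C(C)C)C(C)C)cc1)[C@H]2c1cc(OC)cc(=O)o1 | intermediate
16 | (1R,6S,7S,8S)-5-methoxy-8-(4-methoxy-2-oxo-2H-pyran-6-yl)-7-[4-(triisopropylsilyloxy)phenyl]-1-{(E)-2-[4-(triisopropylsilyloxy)phenyl]ethenyl}-2-oxabicyclo[4.2.0]oct-4-en-3-one | COC1=CC(=O)O[C@]2(/C=C/c3ccc(O[Si](C(C)C)(C(C)C)C(C)C)cc3)[C@H]1[C@H](c1ccc(O[Si](C(C)C)(C(C)C)C(C)C)cc1)[C@H]2c1cc(OC)cc(=O)o1 | intermediate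
17 | (1R,6S,7S,8S)-7-(4-hydroxyphenyl)-1-[(E)-2-(4-hydroxyphenyl)ethenyl]-5-methoxy-8-(4-methoxy-2-oxo-2H-pyran-6-yl)-2-oxabicyclo[4.2.0]oct-4-en-3-one | COC1=CC(=O)O[C@]2(/C=C/c3ccc(O)cc3)[C@H]1[C@H](c1ccc(O)cc1)[C@H]2c1cc(OC)cc(=O)o1 | target

**Count and risks**

Total: 10 steps. Longest linear sequence: 8 steps (1 → 2 → 3 → 7 → 9 → 11 → 12 → 16 → 17).

Steps most likely to fail:

1. Step 9 (proposed new method). The alkoxy radical may form inefficiently at the hindered carbinol, or abstract the benzylic hydrogen on C7 by 1,5-hydrogen transfer in place of cleaving the C1–carbinol bond. Radical 15 may also open the cyclobutane (C6–C7 cleavage, which re-aromatises ring A) before it is captured; the fallback shares this last risk, which only a higher sulfone concentration addresses. Fallback by known chemistry, setting out from 12 and returning at 16: Dess–Martin oxidation should give the methyl ketone F1; TMSOTf/Et3N should give the trimethylsilyl enol ether F2; Rubottom oxidation (mCPBA, then mild acid) should give the hydroxymethyl ketone F3; periodic acid should cleave this to the carboxylic acid F4. Visible-light photoredox decarboxylative vinylation of this α-oxy acid with 13 (Ir[dF(CF3)ppy]2(dtbbpy)PF6, CsHCO3, 1,4-dioxane, blue LEDs) should then give 16 through the same ring-fusion radical without any alkoxy radical.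

2. Step 5. The ester prefers its extended conformation, in which the cinnamate cannot reach C6, so unproductive decay, E/Z isomerisation and intermolecular dimerisation may outrun ring closure. The benzylic radical centre of 8 may also close with the aryl group on the wrong face of C7. Fallback with a silicon tether, setting out from 3 and 6 and returning at 9: reduction of 6 through its mixed anhydride (iBuOCOCl, N-methylmorpholine; NaBH4) should give the cinnamyl alcohol F5; joining 3 and this alcohol with iPr2SiCl2/imidazole should give the silylene bis-ether F6; the same sensitised [2+2] should give the tricyclic siloxane F7, whose seven-membered temporary ring has no ester conformer problem. HF·pyridine should release the diol F8 with the aryl silyl ether intact, and TEMPO/PhI(OAc)2 oxidative lactonisation should give 9.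

3. Step 6. The alkoxide set free on the carbinol sits next to the ring A lactone oxygen; acyl transfer to it would unmask a tertiary cyclobutanolate that fragments by retro-aldol cleavage, and the dianion may also attack ring A. Fallback under non-basic opening, setting out from 9 and returning at 11: aminolysis with AlMe3/MeNHOMe·HCl should give the hydroxy N-methoxy-N-methylamide F9; TESOTf/2,6-lutidine should give its triethylsilyl ether F10; the lithium dienolate of 2,2,6-trimethyl-4H-1,3-dioxin-4-one (LiHMDS, THF, −78 °C) should acylate to the keto dioxinone F11; heating in toluene (loss of acetone, ketene cyclisation) should give the silyl-protected hydroxypyranone F12; AcOH/THF/H2O should remove the triethylsilyl group and return 11.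

**Further compounds**

F1 | step 9 | methyl ketone (C1–C(=O)CH3 in place of the carbinol of 12) | COC1=CC(=O)O[C@]2(C(C)=O)[C@H]1[C@H](c1ccc(O[Si](C(C)C)(C(C)C)C(C)C)cc1)[C@H]2c1cc(OC)cc(=O)o1
F2 | step 9 | trimethylsilyl enol ether of F1 | COC1=CC(=O)O[C@]2(C(=C)O[Si](C)(C)C)[C@H]1[C@H](c1ccc(O[Si](C(C)C)(C(C)C)C(C)C)cc1)[C@H]2c1cc(OC)cc(=O)o1
F3 | step 9 | hydroxymethyl ketone (C1–C(=O)CH2OH) | COC1=CC(=O)O[C@]2(C(=O)CO)[C@H]1[C@H](c1ccc(O[Si](C(C)C)(C(C)C)C(C)C)cc1)[C@H]2c1cc(OC)cc(=O)o1
F4 | step 9 | carboxylic acid (C1–CO2H) | COC1=CC(=O)O[C@]2(C(O)=O)[C@H]1[C@H](c1ccc(O[Si](C(C)C)(C(C)C)C(C)C)cc1)[C@H]2c1cc(OC)cc(=O)o1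
F5 | step 5 | (E)-3-[4-(triisopropylsilyloxy)phenyl]prop-2-en-1-ol | OC/C=C/c1ccc(O[Si](C(C)C)(C(C)C)C(C)C)cc1
F6 | step 5 | diisopropylsilylene bis-ether of 3 and F5 | C[C@@H](O[Si](C(C)C)(C(C)C)OC/C=C/c1ccc(O[Si](C(C)C)(C(C)C)C(C)C)cc1)c1cc(OC)cc(=O)o1
F7 | step 5 | tricyclic siloxane [2+2] adduct (C1–CH(CH3)–O–Si(iPr)2–O–CH2–C8 ring) | COC1=CC(=O)O[C@]2([C@@H](C)O[Si](C(C)C)(C(C)C)OC3)[C@H]1[C@H](c1ccc(O[Si](C(C)C)(C(C)C)C(C)C)cc1)[C@H]23
F8 | step 5 | diol (C1–(R)-CH(OH)CH3 and C8–CH2OH) | COC1=CC(=O)O[C@]2([C@@H](C)O)[C@H]1[C@H](c1ccc(O[Si](C(C)C)(C(C)C)C(C)C)cc1)[C@H]2CO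
F9 | step 6 | hydroxy N-methoxy-N-methylamide (C8–C(=O)N(OMe)Me) | COC1=CC(=O)O[C@]2([C@@H](C)O)[C@H]1[C@H](c1ccc(O[Si](C(C)C)(C(C)C)C(C)C)cc1)[C@H]2C(=O)N(C)OC
F10 | step 6 | triethylsilyl ether of F9 | COC1=CC(=O)O[C@]2([C@@H](C)O[Si](CC)(CC)CC)[C@H]1[C@H](c1ccc(O[Si](C(C)C)(C(C)C)C(C)C)cc1)[C@H]2C(=O)N(C)OC
F11 | step 6 | keto dioxinone (C8–C(=O)CH2–(2,2-dimethyl-4-oxo-4H-1,3-dioxin-6-yl)) | COC1=CC(=O)O[C@]2([C@@H](C)O[Si](CC)(CC)CC)[C@H]1[C@H](c1ccc(O[Si](C(C)C)(C(C)C)C(C)C)cc1)[C@H]2C(=O)CC1=CC(=O)OC(C)(C)O1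
F12 | step 6 | triethylsilyl ether of 11 | COC1=CC(=O)O[C@]2([C@@H](C)O[Si](CC)(CC)CC)[C@H]1[C@H](c1ccc(O[Si](C(C)C)(C(C)C)C(C)C)cc1)[C@H]2c1cc(O)cc(=O)o1
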